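**Plan**

- Retrosynthesis (germacranolide numbering): the C1/C10 oxirane, the ester C–O bonds at C3 and C8 and C11=C13 are removed first; the lactone is cut back to a C6 alcohol and a C12 primary alcohol, and C8–O to C8–Si.
- The ten-membered ring then shows Z C4=C5, oxygen on C6 and the E C1=C10 alkene as C5=C4 … C6(=O)–C7–C8–C9–C10=C1, the 1,5-relationship of an oxy-Cope product. So C8–C9 is cut and C1–C6 rejoined to a trans-1,2-dialkenylcyclohex-2-enol.
- This carbinol is cut at C6–C7 into a cyclohexenone made from (R)-carvone and a silylalkyne that already carries C7, C8, C11 and C12; the epoxyangelic acid is made separately from methyl angelate.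
- Forward ring order: cyclohexene (carvone) → ten-membered ring (ring expansion) → γ-lactone (oxidative lactonisation) → oxirane (last step).
- Stereochemistry: C3 is the carvone carbonyl carbon (Luche reduction, Mitsunobu inversion); the carvone stereocentre steers the alkenyl addition and the chair transition state relays it to C8; C7 and C6 come from attack on the outer face of the ten-membered enolate and ketone, C1/C10 from peripheral epoxidation, the side-chain epoxide from a Sharpless epoxidation.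

Key step: step 8

Remark: germacranolide numbers (C1–C10 ring, C11–C13 lactone carbons, α = face of H-7) are used from step 7 on, the target is taken as the (1R,3S,6R,7R,8R,10R) isomer with a (2R,3R)-epoxyangelate as drawn, and the CIP label of C7 changes with the substituent on C8 although its geometry does not.
Abbreviations: Bn = benzyl, TBS = tert-butyldimethylsilyl, TIPS = triisopropylsilyl, TES = triethylsilyl.

**Route**

Step 1
Reactants: 1 (R)-(−)-carvone
Product: 2 (1R,5R)-cis-carveol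
Conditions: NaBH4, CeCl3·7H2O, MeOH, −78 °C
Reagents that add atoms: none
Why: Luche reduction is 1,2-selective on the enone, and axial hydride delivery to the half-chair with the isopropenyl group equatorial gives the equatorial, cis hydroxyl, so the new carbinol centre is R.

Step 2
Reactants: 2 (1R,5R)-cis-carveol
Product: 3 (1S,5R)-trans-carveyl 4-nitrobenzoate
Conditions: 4-nitrobenzoic acid, PPh3, DIAD, THF, 0 °C to rt
Reagents that add atoms: 4-nitrobenzoic acid, OC(=O)c1ccc(cc1)[N+](=O)[O-]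
Why: The Mitsunobu reaction esterifies the secondary allylic alcohol with SN2 inversion, turning the carbinol centre from R to S (the later C3, where S is needed).

Step 3
Reactants: 3 (1S,5R)-trans-carveyl 4-nitrobenzoate
Product: 4 (1S,5R)-trans-carveol
Conditions: K2CO3 (cat.), MeOH, rt
Reagents that add atoms: none
Why: Base-catalysed transesterification with methanol removes the nitrobenzoate without touching either stereocentre.

Step 4
Reactants: 4 (1S,5R)-trans-carveol
Product: 5 (1S,5R)-trans-carveol TIPS ether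
Conditions: TIPSOTf, 2,6-lutidine, CH2Cl2, 0 °C
Reagents that add atoms: triisopropylsilyl trifluoromethanesulfonate, CC(C)[Si](OS(=O)(=O)C(F)(F)F)(C(C)C)C(C)C
Why: Silylation with the silyl triflate and a hindered base is the standard way to protect a hindered secondary alcohol, and TIPS is chosen because it survives the chromium oxidation, the organometallic steps, potassium alkoxide and a short fluoride treatment.

Step 5
Reactants: 5 (1S,5R)-trans-carveol TIPS ether
Product: 6 (4S,6R)-3-methyl-6-(prop-1-en-2-yl)-4-[(triisopropylsilyl)oxy]cyclohex-2-en-1-one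
Conditions: CrO3, 3,5-dimethylpyrazole, CH2Cl2, −20 °C
Reagents that add atoms: chromium trioxide CrO3, O=[Cr](=O)=O
Why: Allylic C–H oxidation with the CrO3–3,5-dimethylpyrazole complex converts the only ring methylene next to the trisubstituted alkene into the enone carbonyl (as limonene gives isopiperitenone), and the cold non-basic medium leaves the α-carbonyl isopropenyl centre (R) and the silyloxy centre (S) unchanged.

Step 6
Reactants: 7 tert-butyl(but-3-yn-1-yloxy)dimethylsilane
Product: 9 benzyl{4-[(tert-butyldimethylsilyl)oxy]but-1-yn-1-yl}dimethylsilane, via lithium acetylide 8 (not isolated)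
Conditions: n-BuLi, THF, −78 °C; then BnMe2SiCl, −78 °C to rt
Reagents that add atoms: benzylchlorodimethylsilane, C[Si](C)(Cl)Cc1ccccc1
Why: C-silylation of acetylide 8 with a chlorosilane is the standard alkynylsilane synthesis, and the benzyldimethylsilyl group is chosen because it can later be oxidised to a hydroxyl by fluoride and peroxide without electrophiles that would attack the alkenes.

Step 7
Reactants: 6 (4S,6R)-3-methyl-6-(prop-1-en-2-yl)-4-[(triisopropylsilyl)oxy]cyclohex-2-en-1-one; 9 benzyl{4-[(tert-butyldimethylsilyl)oxy]but-1-yn-1-yl}dimethylsilane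
Product: 11 (1R,4S,6R)-1-[(1E)-1-(BnMe2Si)-4-(TBSO)but-1-en-2-yl]-3-methyl-6-(prop-1-en-2-yl)-4-(TIPSO)cyclohex-2-en-1-ol, via titanium alkyne complex 10 (not isolated)
Conditions: 9, Ti(OiPr)4, iPrMgCl (2 equiv), Et2O, −78 to −50 °C; then 6, −50 to 0 °C; then H2O
Reagents that add atoms: none
Why: Reductive coupling of an internal alkyne with a ketone through the divalent titanium alkoxide complex 10 forms the C6–C7 bond at the alkyne carbon remote from silicon and, after protonolysis of the Ti–C8 bond, leaves hydrogen cis to the carbinol carbon, so silicon is trans to it and cis to the C11–C12 chain; the bulky reagent adds to the carbonyl face opposite the neighbouring isopropenyl group, making the tertiary carbinol centre R with the two alkenyl groups trans.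

Step 8
Reactants: 11 (1R,4S,6R)-1-[(1E)-1-(BnMe2Si)-4-(TBSO)but-1-en-2-yl]-3-methyl-6-(prop-1-en-2-yl)-4-(TIPSO)cyclohex-2-en-1-ol
Product: 14 (2Z,4S,6E,9R,10S)-9-(BnMe2Si)-10-[2-(TBSO)ethyl]-3,7-dimethyl-4-(TIPSO)cyclodeca-2,6-dien-1-one, via potassium alkoxide 12 (not isolated), via potassium enolate 13 (not isolated)
Conditions: KH, 18-crown-6, THF, 0 to 40 °C; then AcOH, THF, −78 °C
Reagents that add atoms: none
Why: KH with 18-crown-6 turns 11 into the free alkoxide 12, whose oxyanion weakens the C1–C6 bond so that a concerted [3,3] sigmatropic shift joins C8 to C9 as C1–C6 breaks and gives enolate 13; the closest known reaction type is the anionic oxy-Cope rearrangement of trans-1,2-dialkenylcyclohexanols to cyclodec-5-enones. The ten-membered ring is formed not by an exo or endo cyclisation but by four-atom ring expansion of the cyclohexene through a chair transition state with both ring bonds equatorial, so the cyclohexene alkene is carried over as Z C4=C5 and the new C1=C10 alkene is E. C8 is controlled by the E vinylsilane: silicon sits equatorial on the chair, so the configuration of the carbinol carbon and its isopropenyl-bearing neighbour is transferred to C8 (R). C7 is controlled by the locked planar chirality of the fully substituted E enolate 13, in which neither the O–K group nor the side chain can pass through the ring: AcOH at −78 °C protonates the exposed face, the one that carries H-8, so the C11–C12 chain ends up cis to silicon (7S). The step needs the chair rather than a boat and a [3,3] rather than a [1,3] shift, which the trans arrangement of the two alkenyl groups secures, and it needs silicon to stay on carbon, which its position trans to the alkoxide across the alkene and the lack of a β-leaving group in 13 secure.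

Step 9
Reactants: 14 (2Z,4S,6E,9R,10S)-9-(BnMe2Si)-10-[2-(TBSO)ethyl]-3,7-dimethyl-4-(TIPSO)cyclodeca-2,6-dien-1-one
Product: 15 (1R,2Z,4S,6E,9R,10S)-9-(BnMe2Si)-10-[2-(TBSO)ethyl]-3,7-dimethyl-4-(TIPSO)cyclodeca-2,6-dien-1-ol
Conditions: NaBH4, CeCl3·7H2O, MeOH/THF, −78 °C
Reagents that add atoms: none
Why: Luche reduction attacks the enone carbonyl 1,2 and from outside the ring: with the carbonyl still eclipsing C7–C8 as in enolate 13, H-7 lies on the open face and hydride enters beside it, which should give the 6R (6α) alcohol trans to the C7 chain (macrocyclic peripheral attack).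

Step 10
Reactants: 15 (1R,2Z,4S,6E,9R,10S)-9-(BnMe2Si)-10-[2-(TBSO)ethyl]-3,7-dimethyl-4-(TIPSO)cyclodeca-2,6-dien-1-ol
Product: 16 (1R,2Z,4S,6E,9R,10S)-9-(BnMe2Si)-10-(2-hydroxyethyl)-3,7-dimethyl-4-(TIPSO)cyclodeca-2,6-dien-1-ol
Conditions: HF·pyridine, pyridine, THF, 0 °C
Reagents that add atoms: none
Why: Buffered HF·pyridine cleaves a primary TBS ether much faster than a hindered secondary TIPS ether and does not attack the carbon-bound benzyldimethylsilyl group (selective desilylation).

Step 11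
Reactants: 16 (1R,2Z,4S,6E,9R,10S)-9-(BnMe2Si)-10-(2-hydroxyethyl)-3,7-dimethyl-4-(TIPSO)cyclodeca-2,6-dien-1-ol
Product: 18 (3S,6R,7S,8R)-8-(BnMe2Si)-3-(TIPSO)-13-norgermacra-1(10)E,4Z-dien-12,6-olide, via lactol 17 (not isolated)
Conditions: TEMPO (20 mol%), PhI(OAc)2, CH2Cl2, rt
Reagents that add atoms: none
Why: Oxidative lactonisation of a 1,4-diol: TEMPO/PhI(OAc)2 oxidises the primary alcohol selectively, the aldehyde closes onto the C6 hydroxyl as lactol 17 and this is oxidised on to the γ-lactone, whose trans ring fusion follows from the C6 and C7 centres already set.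

Step 12
Reactants: 18 (3S,6R,7S,8R)-8-(BnMe2Si)-3-(TIPSO)-13-norgermacra-1(10)E,4Z-dien-12,6-olide
Product: 20 (3S,6R,7R,8R)-8-hydroxy-3-(TIPSO)-13-norgermacra-1(10)E,4Z-dien-12,6-olide, via fluorosilane 19 (not isolated)
Conditions: Bu4NF, THF, 0 °C; then KHCO3, 30% H2O2, MeOH, rt
Reagents that add atoms: hydrogen peroxide, OO
Why: Tamao–Fleming oxidation in its benzyldimethylsilane form: fluoride removes the benzyl group to give fluorosilane 19, hydroperoxide adds to silicon and C8 migrates from silicon to oxygen with retention (8R, 8β-OH), while the alkenes and the hindered TIPS ether should survive the short, cold fluoride treatment.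

Step 13
Reactants: 20 (3S,6R,7R,8R)-8-hydroxy-3-(TIPSO)-13-norgermacra-1(10)E,4Z-dien-12,6-olide
Product: 21 (3S,6R,7S,8R)-8-(TESO)-3-(TIPSO)-13-norgermacra-1(10)E,4Z-dien-12,6-olide
Conditions: TESCl, imidazole, DMF, 0 °C
Reagents that add atoms: chlorotriethylsilane, CC[Si](Cl)(CC)CC
Why: Silylation protects the C8 hydroxyl so that its alkoxide cannot open the lactone in the enolate step, and TES can later be removed in the presence of TIPS.

Step 14
Reactants: 21 (3S,6R,7S,8R)-8-(TESO)-3-(TIPSO)-13-norgermacra-1(10)E,4Z-dien-12,6-olide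
Product: 25 (3S,6R,7S,8R)-8-(TESO)-3-(TIPSO)germacra-1(10)E,4Z,11(13)-trien-12,6-olide, via lithium enolate 22 (not isolated), via Mannich base 23 (not isolated), via ammonium iodide 24 (not isolated)
Conditions: LiN(iPr)2, THF, −78 °C; CH2=NMe2+ I−, −78 °C to rt; then MeI, MeOH, rt; then aq. NaHCO3, EtOAc
Reagents that add atoms: Eschenmoser's salt (N,N-dimethylmethyleneiminium iodide), C=[N+](C)C.[I-]
Why: α-Methylenation of a lactone by the Mannich route: enolate 22 is aminomethylated to 23, methylation gives ammonium salt 24 and mild base induces β-elimination to the exocyclic C11=C13 alkene, with no stereocentre formed or lost.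

Step 15
Reactants: 25 (3S,6R,7S,8R)-8-(TESO)-3-(TIPSO)germacra-1(10)E,4Z,11(13)-trien-12,6-olide
Product: 26 (3S,6R,7R,8R)-8-hydroxy-3-(TIPSO)germacra-1(10)E,4Z,11(13)-trien-12,6-olide
Conditions: HF·pyridine, pyridine, THF, 0 °C
Reagents that add atoms: none
Why: Selective desilylation with buffered HF·pyridine removes the TES ether and leaves the hindered TIPS ether and the α-methylene lactone intact.

Step 16
Reactants: 27 methyl angelate
Product: 28 (2Z)-2-methylbut-2-en-1-ol (angelyl alcohol)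
Conditions: iBu2AlH, CH2Cl2, −78 °C
Reagents that add atoms: none
Why: iBu2AlH reduces the conjugated ester to the allylic alcohol by 1,2-hydride addition without isomerising the Z alkene.

Step 17
Reactants: 28 (2Z)-2-methylbut-2-en-1-ol
Product: 29 [(2S,3R)-2,3-dimethyloxiran-2-yl]methanol
Conditions: Ti(OiPr)4 (10 mol%), L-(+)-diethyl tartrate (12 mol%), tBuOOH, 4 Å molecular sieves, CH2Cl2, −20 °C
Reagents that add atoms: tert-butyl hydroperoxide, CC(C)(C)OO
Why: Sharpless asymmetric epoxidation of a primary allylic alcohol, in which L-(+)-diethyl tartrate delivers oxygen to the same enantioface as in the conversion of geraniol into (2S,3S)-epoxygeraniol, here giving the (2S,3R)-epoxy alcohol with the two methyl groups trans as in the Z alkene.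

Step 18
Reactants: 29 [(2S,3R)-2,3-dimethyloxiran-2-yl]methanol
Product: 31 (2R,3R)-2,3-dimethyloxirane-2-carboxylic acid, via epoxy aldehyde 30 (not isolated)
Conditions: RuCl3·H2O (2 mol%), NaIO4, CCl4/MeCN/H2O, rt
Reagents that add atoms: water (the new carboxyl oxygen enters through the aldehyde hydrate), O
Why: RuO4 generated catalytically from RuCl3 and NaIO4 oxidises a primary epoxy alcohol through aldehyde 30 to the glycidic acid without opening the epoxide, and only the CIP label at C2 changes from S to R.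

Step 19
Reactants: 26 (3S,6R,7R,8R)-8-hydroxy-3-(TIPSO)germacra-1(10)E,4Z,11(13)-trien-12,6-olide; 31 (2R,3R)-2,3-dimethyloxirane-2-carboxylic acid
Product: 33 (3S,6R,7R,8R)-8-{[(2R,3R)-2,3-dimethyloxirane-2-carbonyl]oxy}-3-(TIPSO)germacra-1(10)E,4Z,11(13)-trien-12,6-olide, via mixed anhydride 32 (not isolated)
Conditions: 31, 2,4,6-trichlorobenzoyl chloride, Et3N, THF, rt; then 26, DMAP, toluene, rt
Reagents that add atoms: none
Why: Yamaguchi esterification: mixed anhydride 32 acylates the hindered secondary C8 hydroxyl under DMAP catalysis with retention at C8, and the acid has no α-hydrogen to epimerise.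

Step 20
Reactants: 33 (3S,6R,7R,8R)-8-{[(2R,3R)-2,3-dimethyloxirane-2-carbonyl]oxy}-3-(TIPSO)germacra-1(10)E,4Z,11(13)-trien-12,6-olide
Product: 34 (3S,6R,7R,8R)-8-{[(2R,3R)-2,3-dimethyloxirane-2-carbonyl]oxy}-3-hydroxygermacra-1(10)E,4Z,11(13)-trien-12,6-olide
Conditions: Bu4NF, AcOH, THF, 0 °C to rt
Reagents that add atoms: none
Why: Fluoride desilylation buffered with acetic acid removes the TIPS ether while keeping the medium too weakly basic for conjugate addition to the α-methylene lactone, acyl migration or epoxide opening.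

Step 21
Reactants: 34 (3S,6R,7R,8R)-8-{[(2R,3R)-2,3-dimethyloxirane-2-carbonyl]oxy}-3-hydroxygermacra-1(10)E,4Z,11(13)-trien-12,6-olide
Product: 35 (3S,6R,7R,8R)-8-{[(2R,3R)-2,3-dimethyloxirane-2-carbonyl]oxy}-3-(3-methylbutanoyloxy)germacra-1(10)E,4Z,11(13)-trien-12,6-olide
Conditions: isovaleric anhydride, DMAP, Et3N, CH2Cl2, 0 °C
Reagents that add atoms: 3-methylbutanoic (isovaleric) anhydride, CC(C)CC(=O)OC(=O)CC(C)C
Why: DMAP-catalysed acylation of the secondary allylic C3 alcohol with the anhydride gives the isovalerate with retention.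

Step 22
Reactants: 35 (3S,6R,7R,8R)-8-{[(2R,3R)-2,3-dimethyloxirane-2-carbonyl]oxy}-3-(3-methylbutanoyloxy)germacra-1(10)E,4Z,11(13)-trien-12,6-olide
Product: 36 CNP0167461.2
Conditions: mCPBA, NaHCO3, CH2Cl2, 0 °C
Reagents that add atoms: 3-chloroperoxybenzoic acid, OOC(=O)c1cccc(Cl)c1
Why: Prilezhaev epoxidation takes the most electron-rich alkene, the trisubstituted E C1=C10 bond, in preference to C4=C5 (deactivated by two allylic acyloxy groups) and the conjugated C11=C13 bond; syn addition turns the E alkene into the trans epoxide, and attack on the outer face of the conformer with the C10 methyl group on the β face should give the 1R,10R (1β,10α) epoxide.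

**Compound list**

1 | (R)-(−)-carvone, (5R)-2-methyl-5-(prop-1-en-2-yl)cyclohex-2-en-1-one | CC(=C)[C@@H]1CC=C(C)C(=O)C1 | starting material
2 | (1R,5R)-cis-carveol, (1R,5R)-2-methyl-5-(prop-1-en-2-yl)cyclohex-2-en-1-ol | CC(=C)[C@@H]1CC=C(C)[C@H](O)C1 | intermediate
3 | (1S,5R)-trans-carveyl 4-nitrobenzoate | CC(=C)[C@@H]1CC=C(C)[C@@H](OC(=O)c2ccc(cc2)[N+](=O)[O-])C1 | intermediate
4 | (1S,5R)-trans-carveol | CC(=C)[C@@H]1CC=C(C)[C@@H](O)C1 | intermediate
5 | triisopropyl{[(1S,5R)-2-methyl-5-(prop-1-en-2-yl)cyclohex-2-en-1-yl]oxy}silane | CC(=C)[C@@H]1CC=C(C)[C@@H](O[Si](C(C)C)(C(C)C)C(C)C)C1 | intermediate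
6 | (4S,6R)-3-methyl-6-(prop-1-en-2-yl)-4-[(triisopropylsilyl)oxy]cyclohex-2-en-1-one | CC(=C)[C@@H]1C(=O)C=C(C)[C@@H](O[Si](C(C)C)(C(C)C)C(C)C)C1 | intermediate
7 | tert-butyl(but-3-yn-1-yloxy)dimethylsilane | C#CCCO[Si](C)(C)C(C)(C)C | starting material
8 | lithium 4-[(tert-butyldimethylsilyl)oxy]but-1-yn-1-ide | [Li+].[C-]#CCCO[Si](C)(C)C(C)(C)C | intermediate (not isolated)
9 | benzyl{4-[(tert-butyldimethylsilyl)oxy]but-1-yn-1-yl}dimethylsilane | CC(C)(C)[Si](C)(C)OCCC#C[Si](C)(C)Cc1ccccc1 | intermediate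
10 | diisopropoxytitanium η2-complex of alkyne 9 (titanacyclopropene) | CC(C)O[Ti]1(OC(C)C)C(CCO[Si](C)(C)C(C)(C)C)=C1[Si](C)(C)Cc1ccccc1 | intermediate (not isolated)
11 | (1R,4S,6R)-1-{(1E)-1-[benzyl(dimethyl)silyl]-4-[(tert-butyldimethylsilyl)oxy]but-1-en-2-yl}-3-methyl-6-(prop-1-en-2-yl)-4-[(triisopropylsilyl)oxy]cyclohex-2-en-1-ol (hydroxyl cis to isopropenyl, alkenyl groups trans) | C=C(C)[C@H]1C[C@H](O[Si](C(C)C)(C(C)C)C(C)C)C(C)=C[C@]1(O)/C(CCO[Si](C)(C)C(C)(C)C)=C/[Si](C)(C)Cc1ccccc1 | intermediate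
12 | potassium alkoxide of 11 | C=C(C)[C@H]1C[C@H](O[Si](C(C)C)(C(C)C)C(C)C)C(C)=C[C@]1([O-])/C(CCO[Si](C)(C)C(C)(C)C)=C/[Si](C)(C)Cc1ccccc1.[K+] | intermediate (not isolated)
13 | potassium C6–C7 enolate of 14 (E ring geometry at C6=C7, Z C4=C5, E C1=C10; 3S, 8R) | [O-]/C1=C(/CCO[Si](C)(C)C(C)(C)C)[C@H]([Si](C)(C)Cc2ccccc2)C/C(C)=C/C[C@H](O[Si](C(C)C)(C(C)C)C(C)C)/C(C)=C\1.[K+] | intermediate (not isolated)
14 | (2Z,4S,6E,9R,10S)-9-[benzyl(dimethyl)silyl]-10-{2-[(tert-butyldimethylsilyl)oxy]ethyl}-3,7-dimethyl-4-[(triisopropylsilyl)oxy]cyclodeca-2,6-dien-1-one (germacranolide numbers: C6 ketone, 3S, 7S, 8R) | O=C1/C=C(/C)[C@@H](O[Si](C(C)C)(C(C)C)C(C)C)C/C=C(\C)C[C@@H]([Si](C)(C)Cc2ccccc2)[C@H]1CCO[Si](C)(C)C(C)(C)C | intermediate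
15 | (1R,2Z,4S,6E,9R,10S)-9-[benzyl(dimethyl)silyl]-10-{2-[(tert-butyldimethylsilyl)oxy]ethyl}-3,7-dimethyl-4-[(triisopropylsilyl)oxy]cyclodeca-2,6-dien-1-ol | O[C@@H]1/C=C(/C)[C@@H](O[Si](C(C)C)(C(C)C)C(C)C)C/C=C(\C)C[C@@H]([Si](C)(C)Cc2ccccc2)[C@H]1CCO[Si](C)(C)C(C)(C)C | intermediate
16 | (1R,2Z,4S,6E,9R,10S)-9-[benzyl(dimethyl)silyl]-10-(2-hydroxyethyl)-3,7-dimethyl-4-[(triisopropylsilyl)oxy]cyclodeca-2,6-dien-1-ol | O[C@@H]1/C=C(/C)[C@@H](O[Si](C(C)C)(C(C)C)C(C)C)C/C=C(\C)C[C@@H]([Si](C)(C)Cc2ccccc2)[C@H]1CCO | intermediate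
17 | lactol of 16 (cyclic hemiacetal of C12 with the C6 oxygen, either anomer) | OC1O[C@@H]2/C=C(/C)[C@@H](O[Si](C(C)C)(C(C)C)C(C)C)C/C=C(\C)C[C@@H]([Si](C)(C)Cc3ccccc3)[C@H]2C1 | intermediate (not isolated)
18 | (3S,6R,7S,8R)-8-[benzyl(dimethyl)silyl]-3-[(triisopropylsilyl)oxy]-13-norgermacra-1(10)E,4Z-dien-12,6-olide (trans-fused γ-lactone; 3β-O, 6α-O, 7α-H, 8β-Si) | O=C1O[C@@H]2/C=C(/C)[C@@H](O[Si](C(C)C)(C(C)C)C(C)C)C/C=C(\C)C[C@@H]([Si](C)(C)Cc3ccccc3)[C@H]2C1 | intermediate
19 | 8-(fluorodimethylsilyl) analogue of 18 | O=C1O[C@@H]2/C=C(/C)[C@@H](O[Si](C(C)C)(C(C)C)C(C)C)C/C=C(\C)C[C@@H]([Si](C)(C)F)[C@H]2C1 | intermediate (not isolated)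
20 | (3S,6R,7R,8R)-8-hydroxy-3-[(triisopropylsilyl)oxy]-13-norgermacra-1(10)E,4Z-dien-12,6-olide | O=C1O[C@@H]2/C=C(/C)[C@@H](O[Si](C(C)C)(C(C)C)C(C)C)C/C=C(\C)C[C@@H](O)[C@H]2C1 | intermediate
21 | (3S,6R,7S,8R)-8-[(triethylsilyl)oxy]-3-[(triisopropylsilyl)oxy]-13-norgermacra-1(10)E,4Z-dien-12,6-olide | O=C1O[C@@H]2/C=C(/C)[C@@H](O[Si](C(C)C)(C(C)C)C(C)C)C/C=C(\C)C[C@@H](O[Si](CC)(CC)CC)[C@H]2C1 | intermediate
22 | lithium enolate of 21 (C11=C12) | [Li+].[O-]C1O[C@@H]2/C=C(/C)[C@@H](O[Si](C(C)C)(C(C)C)C(C)C)C/C=C(\C)C[C@@H](O[Si](CC)(CC)CC)[C@H]2C=1 | intermediate (not isolated)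
23 | 11-[(dimethylamino)methyl] derivative of 21 (both C11 epimers) | CN(C)CC1C(=O)O[C@@H]2/C=C(/C)[C@@H](O[Si](C(C)C)(C(C)C)C(C)C)C/C=C(\C)C[C@@H](O[Si](CC)(CC)CC)[C@@H]12 | intermediate (not isolated)
24 | trimethylammonium iodide from 23 | C[N+](C)(C)CC1C(=O)O[C@@H]2/C=C(/C)[C@@H](O[Si](C(C)C)(C(C)C)C(C)C)C/C=C(\C)C[C@@H](O[Si](CC)(CC)CC)[C@@H]12.[I-] | intermediate (not isolated)
25 | (3S,6R,7S,8R)-8-[(triethylsilyl)oxy]-3-[(triisopropylsilyl)oxy]germacra-1(10)E,4Z,11(13)-trien-12,6-olide | C=C1C(=O)O[C@@H]2/C=C(/C)[C@@H](O[Si](C(C)C)(C(C)C)C(C)C)C/C=C(\C)C[C@@H](O[Si](CC)(CC)CC)[C@@H]12 | intermediate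
26 | (3S,6R,7R,8R)-8-hydroxy-3-[(triisopropylsilyl)oxy]germacra-1(10)E,4Z,11(13)-trien-12,6-olide | C=C1C(=O)O[C@@H]2/C=C(/C)[C@@H](O[Si](C(C)C)(C(C)C)C(C)C)C/C=C(\C)C[C@@H](O)[C@@H]12 | intermediate
27 | methyl angelate, methyl (2Z)-2-methylbut-2-enoate | C/C=C(/C)C(=O)OC | starting material
28 | angelyl alcohol, (2Z)-2-methylbut-2-en-1-ol | C/C=C(/C)CO | intermediate
29 | [(2S,3R)-2,3-dimethyloxiran-2-yl]methanol | OC[C@]1(C)O[C@@H]1C | intermediate
30 | (2R,3R)-2,3-dimethyloxirane-2-carbaldehyde | O=C[C@]1(C)O[C@@H]1C | intermediate (not isolated)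
31 | (2R,3R)-2,3-dimethyloxirane-2-carboxylic acid, (2R,3R)-epoxyangelic acid | OC(=O)[C@]1(C)O[C@@H]1C | intermediate
32 | mixed anhydride of 31 with 2,4,6-trichlorobenzoic acid | O=C(OC(=O)[C@]1(C)O[C@@H]1C)c1c(Cl)cc(Cl)cc1Cl | intermediate (not isolated)
33 | (3S,6R,7R,8R)-8-{[(2R,3R)-2,3-dimethyloxirane-2-carbonyl]oxy}-3-[(triisopropylsilyl)oxy]germacra-1(10)E,4Z,11(13)-trien-12,6-olide | C=C1C(=O)O[C@@H]2/C=C(/C)[C@@H](O[Si](C(C)C)(C(C)C)C(C)C)C/C=C(\C)C[C@@H](OC(=O)[C@]3(C)O[C@@H]3C)[C@@H]12 | intermediate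
34 | (3S,6R,7R,8R)-8-{[(2R,3R)-2,3-dimethyloxirane-2-carbonyl]oxy}-3-hydroxygermacra-1(10)E,4Z,11(13)-trien-12,6-olide | C=C1C(=O)O[C@@H]2/C=C(/C)[C@@H](O)C/C=C(\C)C[C@@H](OC(=O)[C@]3(C)O[C@@H]3C)[C@@H]12 | intermediate
35 | (3S,6R,7R,8R)-8-{[(2R,3R)-2,3-dimethyloxirane-2-carbonyl]oxy}-3-(3-methylbutanoyloxy)germacra-1(10)E,4Z,11(13)-trien-12,6-olide | C=C1C(=O)O[C@@H]2/C=C(/C)[C@@H](OC(=O)CC(C)C)C/C=C(\C)C[C@@H](OC(=O)[C@]3(C)O[C@@H]3C)[C@@H]12 | intermediate
36 | CNP0167461.2, (1R,3S,6R,7R,8R,10R)-1,10-epoxy-8-{[(2R,3R)-2,3-dimethyloxirane-2-carbonyl]oxy}-3-(3-methylbutanoyloxy)germacra-4Z,11(13)-dien-12,6-olide | C=C1C(=O)O[C@@H]2/C=C(/C)[C@@H](OC(=O)CC(C)C)C[C@H]3O[C@]3(C)C[C@@H](OC(=O)[C@]3(C)O[C@@H]3C)[C@@H]12 | target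

**Step count and risks**

Total step count: 22. Longest linear sequence: 18 steps (1–5, 7–15, 19–22).

Steps most likely to fail:

Step 7. The titanium complex may insert the hindered, enolisable ketone only slowly, so that enolisation competes, or it may add to the carbonyl face next to the isopropenyl group (poor facial selectivity). The fallback sets out from 9 (with 6 as partner) and comes back at 11. Cp2ZrCl2 and EtMgBr (2 equiv) in THF take up 9 as 1,1-bis(cyclopentadienyl)-2-[benzyl(dimethyl)silyl]-3-{2-[(tert-butyldimethylsilyl)oxy]ethyl}-1-zirconacyclopent-2-ene F1, with silicon next to zirconium. Ketone 6 then displaces ethene and inserts into the Zr–C bond remote from silicon, and protonolysis gives 11 with the same alkene geometry. This replaces the titanium complex made in the flask by a preformed zirconacycle that can be characterised before the ketone is added and tolerates longer reaction times at room temperature.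

Step 9. Hydride may be delivered to the other carbonyl face if a second conformer of the ten-membered ketone reacts (poor facial selectivity at C6). The fallback sets out from 14 and comes back at 15. The reduction then gives mainly the C6 epimer, (1S,2Z,4S,6E,9R,10S)-9-[benzyl(dimethyl)silyl]-10-{2-[(tert-butyldimethylsilyl)oxy]ethyl}-3,7-dimethyl-4-[(triisopropylsilyl)oxy]cyclodeca-2,6-dien-1-ol F2. Mitsunobu reaction with 4-nitrobenzoic acid, PPh3 and DIAD inverts it to the (1R)-configured 4-nitrobenzoate of 15 F3, and K2CO3 in MeOH releases 15. This replaces face-selective reduction by SN2 inversion of the isolated epimer.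

Step 22. The peracid may attack the other face of C1=C10 through the conformer that turns the C10 methyl group to the α side, or C4=C5 may be epoxidised as well. The fallback sets out from 35 and ends at 36. Shi epoxidation with the D-fructose-derived ketone, KHSO5 and K2CO3 buffer in MeCN/dimethoxymethane/H2O at 0 °C is reagent-controlled, converts E-trisubstituted alkenes into the (R,R)-epoxides required here and is insensitive to the hindered C4=C5 bond. No new compound arises on this way (F0).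

Further compounds
F1 | step 7 | 1,1-bis(cyclopentadienyl)-2-[benzyl(dimethyl)silyl]-3-{2-[(tert-butyldimethylsilyl)oxy]ethyl}-1-zirconacyclopent-2-ene | C1(C=CC=C1)[Zr]2(C3C=CC=C3)C([Si](C)(C)Cc4ccccc4)=C(CCO[Si](C)(C)C(C)(C)C)CC2
F2 | step 9 | (1S,2Z,4S,6E,9R,10S)-9-[benzyl(dimethyl)silyl]-10-{2-[(tert-butyldimethylsilyl)oxy]ethyl}-3,7-dimethyl-4-[(triisopropylsilyl)oxy]cyclodeca-2,6-dien-1-ol | O[C@H]1/C=C(/C)[C@@H](O[Si](C(C)C)(C(C)C)C(C)C)C/C=C(\C)C[C@@H]([Si](C)(C)Cc2ccccc2)[C@H]1CCO[Si](C)(C)C(C)(C)C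
F3 | step 9 | (1R,2Z,4S,6E,9R,10S)-9-[benzyl(dimethyl)silyl]-10-{2-[(tert-butyldimethylsilyl)oxy]ethyl}-3,7-dimethyl-4-[(triisopropylsilyl)oxy]cyclodeca-2,6-dien-1-yl 4-nitrobenzoate | O=C(O[C@@H]1/C=C(/C)[C@@H](O[Si](C(C)C)(C(C)C)C(C)C)C/C=C(\C)C[C@@H]([Si](C)(C)Cc2ccccc2)[C@H]1CCO[Si](C)(C)C(C)(C)C)c1ccc(cc1)[N+](=O)[O-]
F0 | step 22 | none | none
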